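**Retrosynthetic overview**
1. Feature used: in the seven-membered ring (C5–C6–C7–C8–C9–C10–C1) the carbinol carbons C5 and C8 are 1,4-related across C6–C7, and C9, next to C8, is oxygenated. C5–O–C8 is therefore treated as a carbonyl ylide of a C9 ketone, and C6–C7 as a two-carbon dipolarophile.
2. Endgame: C9 ester; trans-8,9-diol from the 8β,9β-epoxide; epoxide from the C8=C9 alkene under C5–OH direction; alkene from the 8-methyl-9-ketone; ketone from SmI2 scission of the temporary C8–O bond.
3. Key disconnection: C5–C6 and C7–C8, by Rh2(OAc)4-mediated ylide formation from diazoketone 12 and (3+2) addition of ethynyl phenyl sulfone.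
4. Precursor: diazoketone from a keto acid, made by Johnson–Claisen rearrangement and ozonolysis on the cyclopentene obtained by ring contraction of (S)-limonene.
5. Ring order: cyclopentane first (steps 2–3); in step 9 the six-membered oxacycle, the dihydrofuran and the cycloheptane together; the oxygen bridge is cut in step 13.

Key step: step 9

Remark on numbering: five-membered ring C1(Me)–C2–C3–C4(iPr)–C5, seven-membered ring C5–C6–C7–C8–C9–C10–C1; β is the face of the C1 methyl, α the other face. In the target C1–Me, C4–iPr, C5–OH, C8–Me and C9–O are β and C8–OH is α; in this numbering it is (1R,4R,5S,8R,9R).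
Assumption: ethynyl phenyl sulfone 13 is bought. If the cycloadduct with the sulfonyl group at C7 forms, it converges with 15 at compound 17.

**Route**

Step 1
Reactants: 1 (S)-(−)-limonene
Product: 2 (S)-(−)-p-menth-1-ene, (4S)-1-methyl-4-(propan-2-yl)cyclohex-1-ene
Conditions: H2 (1 atm), RhCl(PPh3)3 (cat.), toluene/EtOH, rt
Reagents that add atoms: none
Why: Homogeneous catalytic hydrogenation with RhCl(PPh3)3 saturates the 1,1-disubstituted isopropenyl alkene much faster than the trisubstituted ring alkene and leaves the stereocentre untouched.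

Step 2
Reactants: 2 (S)-(−)-p-menth-1-ene
Product: 3 (3S)-6-oxo-3-(propan-2-yl)heptanal
Conditions: O3, CH2Cl2/MeOH, −78 °C; then Me2S, −78 °C to rt
Reagents that add atoms: ozone, [O-][O+]=O
Why: Ozonolysis with reductive work-up cleaves the only alkene to the keto aldehyde without touching the stereocentre.

Step 3
Reactants: 3 (3S)-6-oxo-3-(propan-2-yl)heptanal
Product: 4 (5R)-2-methyl-5-(propan-2-yl)cyclopent-1-ene-1-carbaldehyde
Conditions: piperidine, AcOH, toluene, reflux (Dean–Stark)
Reagents that add atoms: none
Why: Intramolecular aldol condensation through the aldehyde enamine closes the five-membered ring onto the methyl ketone and dehydrates to the conjugated enal; no new stereocentre forms and the isopropyl-bearing carbon is only allylic.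

Step 4
Reactants: 4 (5R)-2-methyl-5-(propan-2-yl)cyclopent-1-ene-1-carbaldehyde
Product: 5 [(5R)-2-methyl-5-(propan-2-yl)cyclopent-1-en-1-yl]methanol
Conditions: NaBH4, CeCl3·7H2O, MeOH, 0 °C
Reagents that add atoms: none
Why: Luche reduction gives clean 1,2-reduction of the enal to the primary allylic alcohol.

Step 5
Reactants: 5 [(5R)-2-methyl-5-(propan-2-yl)cyclopent-1-en-1-yl]methanol; 6 triethyl orthoacetate
Product: 8 ethyl 2-[(1R,3R)-1-methyl-2-methylidene-3-(propan-2-yl)cyclopentyl]acetate, via mixed ketene acetal 7 (not isolated)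
Conditions: MeC(OEt)3 (excess), EtCO2H (cat.), 140 °C, EtOH distilled off
Reagents that add atoms: triethyl orthoacetate (6), CC(OCC)(OCC)OCC
Why: Johnson–Claisen rearrangement: the ketene acetal arm, anchored on the CH2O carbon next to the isopropyl-bearing carbon, should fold over the ring face opposite the isopropyl group, so the [3,3] shift puts CH2CO2Et trans and the methyl cis to isopropyl at the new quaternary C1 and leaves the exocyclic methylene that marks C5.

Step 6
Reactants: 8 ethyl 2-[(1R,3R)-1-methyl-2-methylidene-3-(propan-2-yl)cyclopentyl]acetate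
Product: 9 2-[(1R,3R)-1-methyl-2-methylidene-3-(propan-2-yl)cyclopentyl]acetic acid
Conditions: LiOH, THF/MeOH/H2O, 50 °C; then 1 M HCl
Reagents that add atoms: lithium hydroxide, [Li+].[OH-]
Why: Ester saponification is done before the ketone exists, so the later α-stereocentre C4 never meets hydroxide.

Step 7
Reactants: 9 2-[(1R,3R)-1-methyl-2-methylidene-3-(propan-2-yl)cyclopentyl]acetic acid
Product: 10 2-[(1R,3R)-1-methyl-2-oxo-3-(propan-2-yl)cyclopentyl]acetic acid
Conditions: O3, CH2Cl2/MeOH, −78 °C; then Me2S, −78 °C to rt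
Reagents that add atoms: ozone, [O-][O+]=O
Why: Ozonolysis of the only alkene turns the exocyclic methylene into the C5 ketone under neutral conditions that should not epimerise C4.

Step 8
Reactants: 10 2-[(1R,3R)-1-methyl-2-oxo-3-(propan-2-yl)cyclopentyl]acetic acid
Product: 12 1-diazo-3-[(1R,3R)-1-methyl-2-oxo-3-(propan-2-yl)cyclopentyl]propan-2-one, via mixed carbonic anhydride 11 (not isolated)
Conditions: iBuOCOCl, Et3N, THF, −15 °C; then CH2N2 (excess), Et2O, 0 °C to rt
Reagents that add atoms: diazomethane, C=[N+]=[N-]; isobutyl chloroformate, CC(C)COC(Cl)=O (its atoms stay only in the non-isolated 11)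
Why: Acylation of diazomethane by a mixed anhydride (first stage of the Arndt–Eistert sequence) gives the terminal diazoketone; the anhydride is used because γ-keto acid chlorides close to chlorolactones, and the weak base at low temperature leaves C4 alone.

Step 9
Reactants: 12 1-diazo-3-[(1R,3R)-1-methyl-2-oxo-3-(propan-2-yl)cyclopentyl]propan-2-one; 13 ethynyl phenyl sulfone
Product: 15 oxygen-bridged (C5–O–C8 on the β face) tricyclic 9-ketone with a C6=C7 alkene carrying PhSO2 at C6, via carbonyl ylide 14 (not isolated)
Conditions: Rh2(OAc)4 (2 mol %), 13 (3 equiv), CH2Cl2, rt, slow addition of 12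
Reagents that add atoms: ethynyl phenyl sulfone (13), C#CS(=O)(=O)c1ccccc1
Why: Rh2(OAc)4 removes N2 from 12 to give the electrophilic rhodium carbenoid at C8, and the lone pair of the C5 ketone oxygen attacks it, closing the six-membered oxacycle (O, C5, C1, C10, C9, C8) and releasing carbonyl ylide 14, whose C8 terminus is stabilised by the C9 carbonyl. The ylide then adds to the electron-poor alkyne in a concerted suprafacial (3+2) cycloaddition that forms C5–C6 and C7–C8 together and so closes the 2,5-dihydrofuran ring (O, C5, C6, C7, C8) and the seven-membered carbocycle. The closest known reaction type is the tandem dirhodium-carboxylate cyclisation–cycloaddition of 1-diazo-2,5-diones with acetylenic dipolarophiles. C5 is set by approach of the alkyne to the ylide face opposite the pseudoaxial C1 methyl and the cis C4 isopropyl group, which leaves the bridging oxygen β, and C8 has no freedom because the bridge must span C5 and C8 on one face. Only this facial selectivity is required: the regiochemistry (sulfonyl expected at C6, since nucleophilic C8 bonds to the unsubstituted alkyne carbon) is immaterial after desulfonylation, C1 is quaternary so the ylide cannot be quenched from that side, and slow addition of 12 to excess 13 should keep the 1,4-proton shift from C4–H and ylide dimerisation behind the cycloaddition.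

Step 10
Reactants: 15 bridged vinyl sulfone 9-ketone
Product: 16 9,9-ethylenedioxy ketal of 15
Conditions: TMSOCH2CH2OTMS, TMSOTf (cat.), CH2Cl2, −78 to −20 °C
Reagents that add atoms: 1,2-bis(trimethylsilyloxy)ethane, C[Si](C)(C)OCCO[Si](C)(C)C
Why: Silyl-triflate-catalysed ketalisation masks the hindered α-alkoxy ketone, which would otherwise be open to electron transfer in the next step; vinyl sulfone and bridging ether are inert.

Step 11
Reactants: 16 ketal of the bridged vinyl sulfone
Product: 17 bridged C6=C7 alkene ketal (sulfonyl replaced by H)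
Conditions: 6% Na/Hg, Na2HPO4, MeOH/THF, −20 °C
Reagents that add atoms: none
Why: Sodium-amalgam reductive desulfonylation of a vinyl sulfone: electron transfer breaks C6–S to a vinyl radical/anion that is protonated, and this sp2 carbanion, unlike a saturated α-sulfonyl carbanion, cannot eliminate the C5–O bridge.

Step 12
Reactants: 17 bridged C6=C7 alkene ketal
Product: 19 saturated oxygen-bridged (C5–O–C8) 9-ketone, via saturated ketal 18 (not isolated)
Conditions: H2 (1 atm), 10% Pd/C, EtOAc, rt; filter; then 2 M HCl, THF, 40 °C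
Reagents that add atoms: water, O
Why: Catalytic hydrogenation of the strained disubstituted alkene (C6 and C7 become CH2, no new stereocentre) followed by acetal hydrolysis; hydrogenation comes after desulfonylation because a saturated C6 sulfone β to the bridge oxygen would undergo Julia-type elimination.

Step 13
Reactants: 19 saturated bridged 9-ketone
Product: 20 5β-hydroxy-9-ketone (1β-methyl, 4β-isopropyl, C8 now CH2)
Conditions: SmI2 (2.5 equiv), THF/MeOH, −78 °C
Reagents that add atoms: none
Why: SmI2 cleavage of an α-alkoxy ketone: the C9 ketyl expels the adjacent bridgehead C8–O bond and the resulting samarium enolate is protonated by MeOH, so the oxygen stays on C5 with its β configuration.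

Step 14
Reactants: 20 5β-hydroxy-9-ketone
Product: 21 5β-triethylsilyloxy-9-ketone
Conditions: TESOTf, 2,6-lutidine, CH2Cl2, −78 to 0 °C; mild acidic work-up
Reagents that add atoms: triethylsilyl triflate, CC[Si](CC)(CC)OS(=O)(=O)C(F)(F)F
Why: Silyl triflate silylation of the hindered tertiary alcohol blocks alkoxide and transannular hemiketal chemistry in the enolate steps, and the work-up should return any silyl enol ether or silylated hemiketal to the ketone.

Step 15
Reactants: 21 5β-triethylsilyloxy-9-ketone
Product: 22 8-methyl-5β-triethylsilyloxy-9-ketone (C8 epimer mixture)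
Conditions: LiN(iPr)2 (LDA, 1.1 equiv), THF, −78 °C; MeI, −78 to −40 °C
Reagents that add atoms: iodomethane, CI
Why: Kinetic enolate alkylation: LDA should deprotonate the unhindered C8 methylene and not the neopentyl C10 methylene next to quaternary C1; the new C8 centre forms as an epimer mixture that is erased in step 16.

Step 16
Reactants: 22 8-methyl-5β-triethylsilyloxy-9-ketone
Product: 23 C8=C9 enol triflate (8-methyl, 9-OTf, 5β-OTES)
Conditions: Tf2O, 2,6-di-tert-butyl-4-methylpyridine, CH2Cl2, 0 °C to rt
Reagents that add atoms: triflic anhydride, O=S(=O)(OS(=O)(=O)C(F)(F)F)C(F)(F)F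
Why: Enol triflate formation under thermodynamic control: O-sulfonylation and loss of the tertiary C8 proton should give the tetrasubstituted C8=C9 triflate, the C10 side being less substituted and compressed against quaternary C1.

Step 17
Reactants: 23 C8=C9 enol triflate
Product: 25 5β-hydroxy C8=C9 alkene (8-methyl, 1β-methyl, 4β-isopropyl), via silyl ether alkene 24 (not isolated)
Conditions: Pd(OAc)2 (5 mol %), PPh3, HCO2H, Bu3N, DMF, 60 °C; then Bu4NF, THF, rt to 40 °C
Reagents that add atoms: none
Why: Palladium-catalysed formate reduction of the enol triflate (oxidative addition of zerovalent palladium into C9–OTf, decarboxylation of formate to Pd–H, reductive elimination) gives the trisubstituted alkene without migration, and fluoride then cleaves the silyl ether.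

Step 18
Reactants: 25 5β-hydroxy C8=C9 alkene
Product: 26 8β,9β-epoxide with free 5β-OH
Conditions: VO(acac)2 (5 mol %), t-BuOOH, CH2Cl2, 0 °C to rt
Reagents that add atoms: tert-butyl hydroperoxide, CC(C)(C)OO
Why: Hydroxyl-directed vanadium epoxidation: the vanadium alkoxide of C5–OH should carry the bound peroxide across the ring to the β face of C8=C9, setting C8 and C9 syn to the C5 oxygen.

Step 19
Reactants: 26 8β,9β-epoxide
Product: 27 5β,8α,9β-triol (8β-methyl)
Conditions: HClO4 (cat.), THF/H2O, 0 °C to rt
Reagents that add atoms: water, O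
Why: Acid-catalysed epoxide hydrolysis: water attacks tertiary C8 from the α face with inversion while the C9–O bond keeps its β configuration, giving the trans-diol; with the epoxide and C5–OH on the same face, backside transannular attack by the C5 hydroxyl is geometrically excluded.

Step 20
Reactants: 27 5β,8α,9β-triol; 28 4-methoxybenzoyl chloride
Product: 29 target, (1R,4R,5S,8R,9R)-5,8-dihydroxy-8-methyl ester of 4-methoxybenzoic acid at C9–O (CNP0244624.1)
Conditions: 28 (1.2 equiv), pyridine, DMAP (cat.), CH2Cl2, 0 °C to rt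
Reagents that add atoms: 4-methoxybenzoyl chloride (28), COc1ccc(C(=O)Cl)cc1
Why: DMAP-catalysed acylation is selective for the only secondary hydroxyl (C9); the tertiary C5 and C8 alcohols should not react and no stereocentre changes.

**Compound list**
1 | (S)-(−)-limonene | CC1=CC[C@H](CC1)C(C)=C | starting material
2 | (S)-(−)-p-menth-1-ene | CC1=CC[C@H](CC1)C(C)C | intermediate
3 | (3S)-6-oxo-3-(propan-2-yl)heptanal | O=CC[C@H](CCC(C)=O)C(C)C | intermediate
4 | (5R)-2-methyl-5-(propan-2-yl)cyclopent-1-ene-1-carbaldehyde | O=CC1=C(C)CC[C@@H]1C(C)C | intermediate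
5 | [(5R)-2-methyl-5-(propan-2-yl)cyclopent-1-en-1-yl]methanol | OCC1=C(C)CC[C@@H]1C(C)C | intermediate
6 | triethyl orthoacetate | CC(OCC)(OCC)OCC | starting material
7 | mixed ketene acetal of 5 (1-ethoxyvinyl ether) | C=C(OCC)OCC1=C(C)CC[C@@H]1C(C)C | intermediate (not isolated)
8 | ethyl 2-[(1R,3R)-1-methyl-2-methylidene-3-(propan-2-yl)cyclopentyl]acetate | CCOC(=O)C[C@@]1(C)CC[C@H](C(C)C)C1=C | intermediate
9 | 2-[(1R,3R)-1-methyl-2-methylidene-3-(propan-2-yl)cyclopentyl]acetic acid | OC(=O)C[C@@]1(C)CC[C@H](C(C)C)C1=C | intermediate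
10 | 2-[(1R,3R)-1-methyl-2-oxo-3-(propan-2-yl)cyclopentyl]acetic acid | OC(=O)C[C@@]1(C)CC[C@H](C(C)C)C1=O | intermediate
11 | isobutyl carbonic mixed anhydride of 10 | CC(C)COC(=O)OC(=O)C[C@@]1(C)CC[C@H](C(C)C)C1=O | intermediate (not isolated)
12 | 1-diazo-3-[(1R,3R)-1-methyl-2-oxo-3-(propan-2-yl)cyclopentyl]propan-2-one | [N-]=[N+]=CC(=O)C[C@@]1(C)CC[C@H](C(C)C)C1=O | intermediate (key-step precursor)
13 | ethynyl phenyl sulfone | C#CS(=O)(=O)c1ccccc1 | starting material
14 | six-membered carbonyl ylide (C5=O+–C8H−, C9=O) | O=C1C[C@@]2(C)CC[C@H](C(C)C)C2=[O+][CH-]1 | intermediate (not isolated)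
15 | 5β,8β-oxygen-bridged 9-ketone, C6=C7, 6-phenylsulfonyl, 1β-Me, 4β-iPr | O=C1C[C@@]2(C)CC[C@H](C(C)C)[C@]23O[C@H]1C=C3S(=O)(=O)c1ccccc1 | intermediate (key-step product)
16 | 9,9-ethylenedioxy ketal of 15 | C1COC2(O1)C[C@@]3(C)CC[C@H](C(C)C)[C@]34O[C@H]2C=C4S(=O)(=O)c1ccccc1 | intermediate
17 | desulfonylated bridged C6=C7 alkene ketal | C1COC2(O1)C[C@@]3(C)CC[C@H](C(C)C)[C@]34O[C@H]2C=C4 | intermediate
18 | saturated bridged ketal | C1COC2(O1)C[C@@]3(C)CC[C@H](C(C)C)[C@]34O[C@H]2CC4 | intermediate (not isolated)
19 | saturated 5β,8β-oxygen-bridged 9-ketone | O=C1C[C@@]2(C)CC[C@H](C(C)C)[C@]23O[C@H]1CC3 | intermediate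
20 | 5β-hydroxy-1β-methyl-4β-isopropyl bicyclo[5.3.0]decan-9-one | O=C1C[C@@]2(C)CC[C@H](C(C)C)[C@@]2(O)CCC1 | intermediate
21 | 5β-triethylsilyl ether of 20 | O=C1C[C@@]2(C)CC[C@H](C(C)C)[C@@]2(O[Si](CC)(CC)CC)CCC1 | intermediate
22 | 8-methyl derivative of 21 (C8 epimer mixture, centre removed in step 16) | O=C1C[C@@]2(C)CC[C@H](C(C)C)[C@@]2(O[Si](CC)(CC)CC)CCC1C | intermediate
23 | 8-methyl C8=C9 enol triflate, 5β-OTES | CC1=C(OS(=O)(=O)C(F)(F)F)C[C@@]2(C)CC[C@H](C(C)C)[C@@]2(O[Si](CC)(CC)CC)CC1 | intermediate
24 | 8-methyl C8=C9 alkene, 5β-OTES | CC1=CC[C@@]2(C)CC[C@H](C(C)C)[C@@]2(O[Si](CC)(CC)CC)CC1 | intermediate (not isolated)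
25 | 8-methyl C8=C9 alkene, 5β-OH | CC1=CC[C@@]2(C)CC[C@H](C(C)C)[C@@]2(O)CC1 | intermediate
26 | 8β,9β-epoxide, 5β-OH | O1[C@@H]2C[C@@]3(C)CC[C@H](C(C)C)[C@@]3(O)CC[C@]12C | intermediate
27 | 5β,8α,9β-triol, 8β-methyl | O[C@@H]1C[C@@]2(C)CC[C@H](C(C)C)[C@@]2(O)CC[C@@]1(C)O | intermediate
28 | 4-methoxybenzoyl chloride | COc1ccc(C(=O)Cl)cc1 | starting material
29 | CNP0244624.1, 9β-(4-methoxybenzoate) of 27 | COc1ccc(C(=O)O[C@@H]2C[C@@]3(C)CC[C@H](C(C)C)[C@@]3(O)CC[C@@]2(C)O)cc1 | target

**Step count and risks**
Total step count: 20. Longest linear sequence: 20 steps (1 to 29).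

Steps most likely to fail:

1. Step 9. The moderately reactive alkyne may capture the ylide too slowly, so that a 1,4-proton shift from C4–H to C8 (giving a cyclic enol ether) or ylide dimerisation takes over; facial discrimination may also be incomplete. Fallback, setting out from 12: under the same Rh2(OAc)4 conditions the much more electrophilic and symmetrical acetylene equivalent (E)-1,2-bis(phenylsulfonyl)ethene should give the 6,7-bis(phenylsulfonyl) cycloadduct F1. Ketalisation as in step 10 gives its ketal F2. Treatment with 6% Na/Hg (Na2HPO4, MeOH/THF) then removes both sulfonyl groups by vicinal reductive elimination, which should outrun loss of the β-alkoxy bridge, and the route is rejoined at 17.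

2. Step 18. Oxygen may be transferred to the α face without hydroxyl delivery (the face away from the angular methyl), after which the C5 hydroxyl would open that epoxide across the ring. Fallback, setting out from 22: TMSCl, NaI and Et3N in MeCN give the thermodynamic C8=C9 trimethylsilyl enol ether F3. Rubottom oxidation (mCPBA, NaHCO3, CH2Cl2; then K2CO3, MeOH) gives the tertiary α-hydroxy ketone F4, the peracid attacking the α face away from C5–OTES and C1–Me, so this fallback uses the very facial preference that would defeat step 18. Hydroxyl-directed reduction with Me4NBH(OAc)3 (MeCN/AcOH, −20 °C) delivers hydride from the boron bound at C8–OH to the α face of C9 and gives the 8α,9β-diol silyl ether F5. Bu4NF then frees C5–OH and the route is rejoined at 27.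

3. Step 5. Facial discrimination in the sigmatropic shift may be incomplete, because the isopropyl group is 1,3 to the new quaternary centre, and acid-induced dehydration of the allylic alcohol may compete. Fallback, setting out from 4: Baeyer–Villiger oxidation (mCPBA, NaHCO3, CH2Cl2) gives the enol formate F6. MeLi (2 equiv, THF, 0 °C) releases the regiodefined lithium enolate, which is alkylated anti to the isopropyl group with tert-butyl bromoacetate (DMPU, −78 °C) to give the tert-butyl keto ester F7. CF3CO2H in CH2Cl2 cleaves the ester and the route is rejoined at 10.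

**Further compounds**
F1 | step 9 | 6,7-bis(phenylsulfonyl) 5β,8β-oxygen-bridged 9-ketone (C6/C7 trans, either orientation) | O=C1C[C@@]2(C)CC[C@H](C(C)C)[C@]23O[C@H]1C(S(=O)(=O)c1ccccc1)C3S(=O)(=O)c1ccccc1
F2 | step 9 | 9,9-ethylenedioxy ketal of F1 | C1COC2(O1)C[C@@]3(C)CC[C@H](C(C)C)[C@]34O[C@H]2C(S(=O)(=O)c1ccccc1)C4S(=O)(=O)c1ccccc1
F3 | step 18 | C8=C9 trimethylsilyl enol ether of 22 | CC1=C(O[Si](C)(C)C)C[C@@]2(C)CC[C@H](C(C)C)[C@@]2(O[Si](CC)(CC)CC)CC1
F4 | step 18 | 8α-hydroxy-8β-methyl-5β-triethylsilyloxy-9-ketone | O=C1C[C@@]2(C)CC[C@H](C(C)C)[C@@]2(O[Si](CC)(CC)CC)CC[C@@]1(C)O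
F5 | step 18 | 8α,9β-diol, 5β-triethylsilyl ether | O[C@@H]1C[C@@]2(C)CC[C@H](C(C)C)[C@@]2(O[Si](CC)(CC)CC)CC[C@@]1(C)O
F6 | step 5 | (5R)-2-methyl-5-(propan-2-yl)cyclopent-1-en-1-yl formate | O=COC1=C(C)CC[C@@H]1C(C)C
F7 | step 5 | tert-butyl 2-[(1R,3R)-1-methyl-2-oxo-3-(propan-2-yl)cyclopentyl]acetate | CC(C)(C)OC(=O)C[C@@]1(C)CC[C@H](C(C)C)C1=O
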